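**Assumption:** the target is the free-acid form of D-luciferin 6-O-sulfate, (S) at C4, which is the D-cysteine series. It will be isolated as an ammonium or potassium salt after purification. I checked the CIP assignment of the SMILES: N > CH2S > COOH > H gives S.

## Retrosynthetic overview
1. Target **1** is disconnected at the thiazoline ring to D-cysteine **2** plus 2-cyano-6-sulfooxybenzothiazole **3**. The thiazoline is formed last, and the stereocentre comes intact from **2**.
2. **3** comes from sulfation of phenol **4**. **4** comes from amide **5**, which comes from ester **6**.
3. The benzothiazole ring is formed first. **6** is made in one step from p-benzoquinone **7** and ethyl thiooxamate **8**, in a thio-Nenitzescu-type annulation. The S-addition to the symmetric quinone breaks its symmetry, and the ring closure fixes the OH para to N.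
4. Ring order: benzothiazole (step 1), then thiazoline (step 5).

## Forward route

**Step 1**
Reactants: **7** p-benzoquinone; **8** ethyl thiooxamate (ethyl 2-amino-2-thioxoacetate)
Product: **6** ethyl 6-hydroxybenzothiazole-2-carboxylate
Conditions: BQ (1.5 equiv), EtOH/AcOH 4:1, 25 → 60 °C, 6 h
Reagents that add atoms: none
Why: The thioamide sulfur adds in a thia-Michael fashion to one quinone C=C, and excess quinone reoxidises the adduct. Only the carbonyl ortho to the S-bearing carbon can be attacked by the thioimidate N to close the five-membered ring. Dehydration then gives the aromatic benzothiazole, with the remaining C=O becoming the 6-OH para to N, and the hydroquinone by-product acts as the reductant. Proposed new method: the mechanism is thia-Michael addition, quinone reoxidation, intramolecular N-attack on the carbonyl, then dehydrative aromatisation. The closest known reactions are the Nenitzescu 5-hydroxyindole synthesis and the quinone + thiourea route to 2-amino-6-hydroxybenzothiazole.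

**Step 2**
Reactants: **6**
Product: **5** 6-hydroxybenzothiazole-2-carboxamide
Conditions: 7 N NH3 in MeOH, 0 → 25 °C, 12 h
Reagents that add atoms: ammonia, N
Why: This is aminolysis of an electron-poor heteroaryl ester. The phenol is tolerated as its ammonium phenolate, and there is no stereocentre.

**Step 3**
Reactants: **5**
Product: **4** 6-hydroxybenzothiazole-2-carbonitrile
Conditions: TFAA (3 equiv), pyridine (6 equiv), THF, 0 → 25 °C, 2 h; then aq. NaHCO3/MeOH, 10 min
Reagents that add atoms: none remain in the product. TFAA, O=C(OC(=O)C(F)(F)F)C(F)(F)F, is a dehydrating agent, and the transient aryl trifluoroacetate is cleaved in the work-up.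
Why: Primary amide dehydration with TFAA/pyridine gives the nitrile. The mild bicarbonate work-up removes the aryl trifluoroacetate without attacking the nitrile.

**Step 4**
Reactants: **4**
Product: **3** 6-sulfooxybenzothiazole-2-carbonitrile (potassium salt)
Conditions: SO3·pyridine (3 equiv), DMF, 25 → 40 °C, 4 h; then aq. KHCO3 to pH 7
Reagents that add atoms: sulfur trioxide–pyridine complex, [O-]S(=O)(=O)[n+]1ccccc1 (adds SO3)
Why: SO3·pyridine sulfates phenols chemoselectively to aryl sulfate monoesters, and the 2-cyano group is inert to it. Sulfation is done before the cysteine step so the stereocentre never sees these conditions, and the neutral work-up protects the acid-labile aryl sulfate.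

**Step 5**
Reactants: **3**; **2** D-cysteine (1.3 equiv)
Product: **1** target, (S)-2-(6-sulfooxybenzothiazol-2-yl)-4,5-dihydrothiazole-4-carboxylic acid
Conditions: NaHCO3 to pH 8, MeOH/H2O 1:1, N2, 0 → 25 °C, 30 min; then C18 HPLC (NH4OAc/MeCN)
Reagents that add atoms: none beyond **2**, which is a reactant
Why: This is the luciferin-type cyanobenzothiazole–cysteine condensation. The thiol adds to the nitrile, the amine displaces NH3 in the cyclisation, and the thiazoline forms. The C–H stereocentre of D-cysteine is not involved, so (S) is retained. The short reaction time and pH ≤ 8 limit epimerisation, and the aryl sulfate survives the pH 8 aqueous conditions.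

## Checks
- **Structure:** benzothiazole with the 6-OSO3H para to C3a–N, a 2-linked 4,5-dihydrothiazole and a 4-COOH match the target SMILES.
- **Atom balance:** C6H4O2 + C4H7NO2S – H2O = C10H9NO3S (**6**). The amide, nitrile, sulfate and thiazoline steps follow stoichiometrically. For the last step, C8H3N2O4S2⁻ (**3**) + cysteine – NH3 is consistent.
- **Functional groups:** the ester, amide and nitrile survive their steps. The aryl sulfate is installed only after all acidic and dehydrating steps, and the last step is at pH 8.
- **Stereochemistry:** the only stereocentre is introduced in step 5 from D-cysteine. No later step touches it.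

## Compound list
1 | (S)-2-(6-sulfooxybenzothiazol-2-yl)-4,5-dihydrothiazole-4-carboxylic acid | O=C(O)[C@H]1CSC(c2nc3ccc(OS(=O)(=O)O)cc3s2)=N1 | target
2 | D-cysteine | N[C@H](CS)C(=O)O | starting material
3 | 6-sulfooxybenzothiazole-2-carbonitrile | N#Cc1nc2ccc(OS(=O)(=O)O)cc2s1 | intermediate
4 | 6-hydroxybenzothiazole-2-carbonitrile | N#Cc1nc2ccc(O)cc2s1 | intermediate
5 | 6-hydroxybenzothiazole-2-carboxamide | NC(=O)c1nc2ccc(O)cc2s1 | intermediate
6 | ethyl 6-hydroxybenzothiazole-2-carboxylate | CCOC(=O)c1nc2ccc(O)cc2s1 | intermediate
7 | p-benzoquinone | O=C1C=CC(=O)C=C1 | starting material
8 | ethyl thiooxamate | CCOC(=O)C(N)=S | starting material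

## Totals
Total steps: 5. Longest linear sequence: 5 (the D-cysteine arm is a single convergent step).

## Three steps most likely to fail
1. **Step 1, quinone annulation.** Risks are oxidative dimerisation of the thioamide to a 1,2,4-thiadiazole, over-oxidation, and low yield. Fallback: build the ring from p-anisidine. Treat it with Appel salt to give the iminodithiazole, cyclise with Pd/Cu to 2-cyano-6-methoxybenzothiazole, then demethylate with BBr3 to reach **4** directly. This bypasses steps 1–3.
2. **Step 4, aryl sulfation and isolation.** The phenol is electron-poor, and the sulfate salt is hard to isolate and easy to hydrolyse. Fallback: condense **4** with D-cysteine first to give D-luciferin, then sulfate it enzymatically with an aryl sulfotransferase and p-nitrophenyl sulfate as the donor.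
3. **Step 5, cysteine condensation.** Risks are C4 epimerisation, cystine formation and sulfate loss on isolation. Fallback: convert nitrile **3** to its imidate, condense with D-cysteine methyl ester, and hydrolyse the ester with pig liver esterase at pH 7. Sulfate-labile acid or strong base is avoided.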